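**Retrosynthetic overview**
1. Target 13 comes from its C5 methyl ether 11 by chelation-assisted O-demethylation.
2. The strategy rests on the benzene ring (C4a, C5, C6, C7, C8, C8a), which bears oxygen only at C5 and C8a: four of its carbons (C4a, C8a, C8, C7) are the diene of a 3-acyl-4-oxy-2-pyrone and the other two (C5 with its oxygen, C6) are a ketene acetal.
3. Ring 11 is therefore cut at C4a–C5 and C6–C7 into pyranopyrandione 7 and 1,1-dimethoxyethene 8 (cycloaddition, then loss of CO2 and methanol).
4. The 4-pyranone ring of 7 is opened at O1–C2 to triketone 6, which comes from 3-acetyl-4-hydroxy-2-pyrone 4 and methyl hexadecanoate 5 (Claisen); 4 comes from 4-hydroxy-2-pyrone 1 and acetic acid 2.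
5. Ring order: the 2-pyrone ring is bought, the 4-pyranone ring is closed in step 3, and the benzene ring is made from the 2-pyrone ring in step 4.

Key step: step 4

Remark: compound 1 is taken as a purchasable catalogue compound; chromone locants (O1, C2, C3, C4, C4a, C5–C8, C8a) are used throughout, and in 7 positions 5 and 6 are the lactone C=O and ring oxygen that the two carbons of 8 later replace.

**Step 1**
Reactants: 1 4-hydroxy-2H-pyran-2-one; 2 acetic acid
Product: 4 3-acetyl-4-hydroxy-2H-pyran-2-one, via 2-oxo-2H-pyran-4-yl acetate 3 (not isolated)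
Conditions: DCC (1.2 equiv), DMAP (0.3 equiv), toluene, rt then 80 °C
Reagents that add atoms: none
Why: Steglich O-acylation of the acidic enol gives enol ester 3, and DMAP then returns the acetyl group to the nucleophilic C3 through an acylpyridinium/pyronate ion pair (Fries-type 1,3 O-to-C acyl shift), the established way to 3-acyl-4-hydroxy-2-pyrones.

**Step 2**
Reactants: 4 3-acetyl-4-hydroxy-2H-pyran-2-one; 5 methyl hexadecanoate
Product: 6 4-hydroxy-3-(3-oxooctadecanoyl)-2H-pyran-2-one
Conditions: LiN(iPr)2 (3.2 equiv), THF, −78 → 0 °C; then 5 (2 equiv), −78 °C → rt; 1 M HCl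
Reagents that add atoms: none
Why: Deprotonation of the enol OH and of the acetyl CH3 should give an O,C-dianion whose carbon terminus attacks the ester in a crossed Claisen condensation, and the product is held as its diketonate until the acidic work-up, as in acylations of β-diketone dianions.

**Step 3**
Reactants: 6 4-hydroxy-3-(3-oxooctadecanoyl)-2H-pyran-2-one
Product: 7 2-pentadecyl-4H,5H-pyrano[4,3-b]pyran-4,5-dione
Conditions: p-TsOH·H2O (10 mol %), toluene, reflux, Dean–Stark
Reagents that add atoms: none
Why: Acid-catalysed cyclodehydration of the chromone type: the enol oxygen on C8a adds to the side-chain ketone (6-exo-trig) and loss of water should give the 4-pyranone ring, the standard closure of o-hydroxyaryl 1,3-diketones.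

**Step 4**
Reactants: 7 2-pentadecyl-4H,5H-pyrano[4,3-b]pyran-4,5-dione; 8 1,1-dimethoxyethene
Product: 11 5-methoxy-2-pentadecyl-4H-chromen-4-one, via bridged lactone cycloadduct 9 (not isolated), via 5,5-dimethoxy-5,6-dihydrochromenone 10 (not isolated)
Conditions: 8 (6 equiv), toluene, 120 °C, sealed tube
Reagents that add atoms: none
Why: The 2-pyrone ring of 7 (diene C4a=C8a–C8=C7) is electron-poor because C4a carries both the lactone carbonyl and the C4 ketone, so it should pair with the electron-rich ketene acetal 8 in an inverse-electron-demand Diels–Alder reaction, probably asynchronous with C6–C7 bonding in the lead. The closest known reaction type is the aryl annulation of 3-alkoxycarbonyl- and 3-acyl-2-pyrones with 1,1-dimethoxyethene, applied here to a pyrone fused to a 4-pyranone. The new six-membered ring closes by intermolecular [4+2] cycloaddition to the bridged lactone 9, which loses CO2 by retro-[4+2] to diene 10, and 1,2-elimination of methanol (C5–OMe, C6–H) then aromatises the ring. No stereocentre survives, since the two bridgehead centres of 9 (C4a, C7) form as a racemate and vanish with the CO2. Regioselectivity is needed and polarity should secure it: the nucleophilic CH2 of 8 bonds to C7, an unsubstituted CH and the δ-acceptor carbon of both carbonyl groups, so the charge is taken up at C4a between two carbonyls, the C(OMe)2 carbon closes there, and the methoxy group ends at C5. Site selectivity over the C2=C3 enone is expected because C2 is alkyl-substituted and deactivated within the vinylogous ester O1–C2=C3–C4=O.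

**Step 5**
Reactants: 11 5-methoxy-2-pentadecyl-4H-chromen-4-one
Product: 13 5-hydroxy-2-pentadecyl-4H-chromen-4-one, via dichloroboron aryloxide chelate 12 (not isolated)
Conditions: BCl3 (1 M in CH2Cl2, 2.5 equiv), CH2Cl2, −78 → 0 °C; then H2O
Reagents that add atoms: none
Why: BCl3 should chelate between the C4 carbonyl oxygen and the peri C5 ether oxygen, chloride removes the methyl group by SN2 to give chelate 12, and water frees the hydrogen-bonded phenol; this is the standard selective cleavage of 5-methoxychromones.

**Compound list**
1 | 4-hydroxy-2H-pyran-2-one | O=c1cc(O)cco1 | starting material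
2 | acetic acid | CC(=O)O | starting material
3 | 2-oxo-2H-pyran-4-yl acetate | CC(=O)Oc1ccoc(=O)c1 | intermediate (not isolated)
4 | 3-acetyl-4-hydroxy-2H-pyran-2-one | CC(=O)c1c(O)ccoc1=O | intermediate
5 | methyl hexadecanoate | CCCCCCCCCCCCCCCC(=O)OC | starting material
6 | 4-hydroxy-3-(3-oxooctadecanoyl)-2H-pyran-2-one (C3 side chain C(=O)–CH2–C(=O)–C15H31) | CCCCCCCCCCCCCCCC(=O)CC(=O)c1c(O)ccoc1=O | intermediate
7 | 2-pentadecyl-4H,5H-pyrano[4,3-b]pyran-4,5-dione | CCCCCCCCCCCCCCCC1=CC(=O)C2=C(C=COC2=O)O1 | intermediate
8 | 1,1-dimethoxyethene | C=C(OC)OC | starting material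
9 | bridged lactone cycloadduct: C4a and C7 of 7 joined by a C(OMe)2–CH2 bridge (C(OMe)2 on C4a), lactone bridge C5(=O)–O6 kept, C8=C8a double bond; racemate, relative configuration fixed by the bicycle | CCCCCCCCCCCCCCCC1=CC(=O)C23C(=O)OC(CC2(OC)OC)C=C3O1 | intermediate (not isolated)
10 | 5,5-dimethoxy-2-pentadecyl-5,6-dihydro-4H-chromen-4-one | CCCCCCCCCCCCCCCC1=CC(=O)C2=C(C=CCC2(OC)OC)O1 | intermediate (not isolated)
11 | 5-methoxy-2-pentadecyl-4H-chromen-4-one | CCCCCCCCCCCCCCCc1cc(=O)c2c(OC)cccc2o1 | intermediate
12 | 5-[(dichloroboranyl)oxy]-2-pentadecyl-4H-chromen-4-one (boron also coordinated by the C4 carbonyl oxygen) | CCCCCCCCCCCCCCCc1cc(=O)c2c(OB(Cl)Cl)cccc2o1 | intermediate (not isolated)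
13 | 5-hydroxy-2-pentadecyl-4H-chromen-4-one | CCCCCCCCCCCCCCCc1cc(=O)c2c(O)cccc2o1 | target

**Step count**
Total steps: 5. Longest linear sequence: 5 steps (1 → 4 → 6 → 7 → 11 → 13).

**Steps most likely to fail**

Step 4. Donation from O1 into the diene may slow the cycloaddition so much that the ketene acetal oligomerises or decomposes first, or the acetal may add to C2 of the 4-pyranone instead of C7. The fallback takes the benzene ring from an arene instead of building it. It sets out from methyl hexadecanoate 5, which would be condensed (LiN(iPr)2, THF, crossed Claisen) with the dianion of purchased 1-(2-hydroxy-6-methoxyphenyl)ethanone F1 to give 1-(2-hydroxy-6-methoxyphenyl)octadecane-1,3-dione F2. Acid cyclodehydration of F2 (H2SO4 cat., AcOH, heat) should close the 4-pyranone ring and return to the route at 11, after which step 5 follows unchanged.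

Step 2. The dianion may take a proton from the enolisable ester instead of acylating, the ester may self-condense, or dianion formation may be incomplete. The fallback makes the C–C bond by an intramolecular acyl shift. It sets out from 4, which would be O-acylated with purchased hexadecanoyl chloride F3 (Et3N, CH2Cl2, 0 °C) to the enol ester 3-acetyl-2-oxo-2H-pyran-4-yl hexadecanoate F4. Treatment of F4 with LiN(SiMe3)2 in THF should form the acetyl enolate, which takes the acyl group from the neighbouring oxygen (Baker–Venkataraman rearrangement), and the route is rejoined at 6.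

Step 3. Under hot acid the 2-pyrone lactone may open and decarboxylate, or the side-chain enol may close onto the lactone carbonyl instead of the C8a oxygen closing onto the ketone. The fallback closes the ring by addition instead of condensation. It sets out from 1 and uses purchased heptadec-1-yne F5, which would be deprotonated with n-BuLi (THF, −78 °C) and carboxylated with CO2 to octadec-2-ynoic acid F6. Coupling of F6 to 1 with DCC and DMAP (O-acylation, then O-to-C acyl shift) should give 4-hydroxy-3-(octadec-2-ynoyl)-2H-pyran-2-one F7. The C8a enol oxygen of F7 then adds to the ynone in a 6-endo-dig oxa-Michael closure (DMAP cat., DMF), which returns to the route at 7.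

**Further compounds**
F1 | step 4 | 1-(2-hydroxy-6-methoxyphenyl)ethanone (purchased) | CC(=O)c1c(O)cccc1OC
F2 | step 4 | 1-(2-hydroxy-6-methoxyphenyl)octadecane-1,3-dione | CCCCCCCCCCCCCCCC(=O)CC(=O)c1c(O)cccc1OC
F3 | step 2 | hexadecanoyl chloride (purchased) | CCCCCCCCCCCCCCCC(=O)Cl
F4 | step 2 | 3-acetyl-2-oxo-2H-pyran-4-yl hexadecanoate | CCCCCCCCCCCCCCCC(=O)Oc1ccoc(=O)c1C(C)=O
F5 | step 3 | heptadec-1-yne (purchased) | CCCCCCCCCCCCCCCC#C
F6 | step 3 | octadec-2-ynoic acid | CCCCCCCCCCCCCCCC#CC(=O)O
F7 | step 3 | 4-hydroxy-3-(octadec-2-ynoyl)-2H-pyran-2-one | CCCCCCCCCCCCCCCC#CC(=O)c1c(O)ccoc1=O
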